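**Retrosynthetic overview**
- The route rests on the quaternary C5 of carbocyclic ring A (C4a, C5, C6, C7, C8, C8a; fused through C4a–C8a to the 2-pyranone ring B). Its methyl and its farnesyl CH2 are nearly alike, so C5 is carried as an exocyclic methylene, which leaves that carbon achiral with two clearly different faces.
- Target ⇐ C6 dioxolane of its 8-keto form (ketal hydrolysis, enolisation of the C6/C8 diketone) ⇐ 3-acyl-4-bromopyranone by an enantioselective reductive Heck closure that forms C4a–C5, closes ring A and turns the methylene into the C5 methyl.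
- Bromopyranone ⇐ C-acylation of 4-hydroxy-6-methylpyran-2-one with a ketal-protected acid, then exchange of the 4-hydroxyl for bromide.
- Ketal acid ⇐ methyl 2-methyl-3-oxobutanoate by two γ-alkylations of its dianion (farnesyl bromide, then ClCH2SPh), ketalisation of the saturated ketone, sulfoxide elimination to the methylene, saponification.
- Ring order: ring B is bought; ring A is closed in the penultimate step.

Key step: step 8

Assumption: the sense of induction of BINAP on this substrate cannot be predicted with confidence, so (R)-BINAP is written and its antipode is to be used if a small trial leads to the (5R) series; the centres formed at C7 (and at C5 before step 4) are carried as mixtures because they are erased later.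

**Route**

Step 1
Reactants: 1 methyl 2-methyl-3-oxobutanoate; 2 (2E,6E)-farnesyl bromide
Product: 4 methyl (6E,10E)-2,7,11,15-tetramethyl-3-oxohexadeca-6,10,14-trienoate (racemic), via sodium lithium dianion 3 (not isolated)
Conditions: NaH, THF, 0 °C; n-BuLi, 0 °C; then 2, 0 °C → rt; 1 M HCl quench
Reagents that add atoms: none
Why: Alkylation of the Weiler dianion of a β-keto ester takes place at the more basic terminal carbon, and a primary allylic bromide reacts there by SN2 without allylic transposition, so the farnesyl CH2 should end up on the carbon that becomes C5 with both E alkenes intact.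

Step 2
Reactants: 4 methyl (6E,10E)-2,7,11,15-tetramethyl-3-oxohexadeca-6,10,14-trienoate
Product: 6 methyl (6E,10E)-2,7,11,15-tetramethyl-3-oxo-4-[(phenylsulfanyl)methyl]hexadeca-6,10,14-trienoate (mixture of diastereomers), via dilithium dianion 5 (not isolated)
Conditions: LiN(iPr)2 (2.2 equiv), THF, −78 → 0 °C; PhSCH2Cl, −78 → 0 °C; 1 M HCl quench
Reagents that add atoms: chloromethyl phenyl sulfide, ClCSc1ccccc1
Why: A second γ-deprotonation gives the dianion of the now γ-monosubstituted keto ester, and enolate alkylation of its γ-carbon by the activated α-chloro sulfide should install the one-carbon unit that later becomes the C5 methylene in a form that is inert to the ketalisation, the new centre being of no consequence.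

Step 3
Reactants: 6 methyl (6E,10E)-2,7,11,15-tetramethyl-3-oxo-4-[(phenylsulfanyl)methyl]hexadeca-6,10,14-trienoate
Product: 7 methyl 2-{2-[(4E,8E)-5,9,13-trimethyl-1-(phenylsulfanyl)tetradeca-4,8,12-trien-2-yl]-1,3-dioxolan-2-yl}propanoate (mixture of diastereomers)
Conditions: (Me3SiOCH2)2, Me3SiOTf (cat.), CH2Cl2, −78 → −20 °C; pyridine quench
Reagents that add atoms: 1,2-bis(trimethylsilyloxy)ethane, C[Si](C)(C)OCCO[Si](C)(C)C
Why: Noyori ketalisation runs aprotically at low temperature and is driven by formation of hexamethyldisiloxane, which should spare the trisubstituted alkenes and the sulfide, and it is placed on the saturated ketone because a free α-methylene ketone would invite conjugate addition of the diol.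

Step 4
Reactants: 7 methyl 2-{2-[(4E,8E)-5,9,13-trimethyl-1-(phenylsulfanyl)tetradeca-4,8,12-trien-2-yl]-1,3-dioxolan-2-yl}propanoate
Product: 9 methyl 2-{2-[(4E,8E)-5,9,13-trimethyltetradeca-1,4,8,12-tetraen-2-yl]-1,3-dioxolan-2-yl}propanoate (racemic), via sulfoxide 8 (not isolated)
Conditions: NaIO4, MeOH/THF/H2O, 0 °C → rt; then PhMe, CaCO3, 110 °C
Reagents that add atoms: none
Why: Periodate oxidises the sulfide to the sulfoxide without touching the alkenes, and the thermal syn elimination (sulfoxide pyrolysis) can only take the single β-hydrogen at C5, so the exocyclic methylene should form regiospecifically next to the ketal.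

Step 5
Reactants: 9 methyl 2-{2-[(4E,8E)-5,9,13-trimethyltetradeca-1,4,8,12-tetraen-2-yl]-1,3-dioxolan-2-yl}propanoate
Product: 10 2-{2-[(4E,8E)-5,9,13-trimethyltetradeca-1,4,8,12-tetraen-2-yl]-1,3-dioxolan-2-yl}propanoic acid (racemic)
Conditions: LiOH, THF/MeOH/H2O, 45 °C; then 1 M HCl to pH 4, 0 °C
Reagents that add atoms: lithium hydroxide, [Li+].[OH-]
Why: Saponification of the methyl ester leaves the base-stable dioxolane and the skipped diene alone, and brief acidification to pH 4 in the cold should free the acid, which is used at once, without loss of the ketal.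

Step 6
Reactants: 10 2-{2-[(4E,8E)-5,9,13-trimethyltetradeca-1,4,8,12-tetraen-2-yl]-1,3-dioxolan-2-yl}propanoic acid; 11 4-hydroxy-6-methylpyran-2-one
Product: 13 4-hydroxy-6-methyl-3-(2-{2-[(4E,8E)-5,9,13-trimethyltetradeca-1,4,8,12-tetraen-2-yl]-1,3-dioxolan-2-yl}propanoyl)-2H-pyran-2-one (racemic), via pyranyl ester 12 (not isolated)
Conditions: DCC, DMAP (1.2 equiv), PhMe, rt then 90 °C
Reagents that add atoms: none
Why: Carbodiimide coupling gives the 4-O-acyl pyranone, which 4-(dimethylamino)pyridine should convert by a Fries-type O-to-C acyl shift into the chelated 3-acyl-4-hydroxypyranone, the usual entry to 3-acyl derivatives of this lactone, while the dioxolane keeps C6 from condensing with the 4-hydroxyl.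

Step 7
Reactants: 13 4-hydroxy-6-methyl-3-(2-{2-[(4E,8E)-5,9,13-trimethyltetradeca-1,4,8,12-tetraen-2-yl]-1,3-dioxolan-2-yl}propanoyl)-2H-pyran-2-one
Product: 14 4-bromo-6-methyl-3-(2-{2-[(4E,8E)-5,9,13-trimethyltetradeca-1,4,8,12-tetraen-2-yl]-1,3-dioxolan-2-yl}propanoyl)-2H-pyran-2-one (racemic; C7 epimers in isochromene numbering)
Conditions: Ph3PBr2, Et3N, MeCN/CH2Cl2, 0 °C → rt; used without storage
Reagents that add atoms: triphenylphosphine dibromide, BrP(Br)(c1ccccc1)(c1ccccc1)c1ccccc1
Why: The Piers conversion of a 1,3-dicarbonyl enol into a β-bromo enone (O-phosphonium formation, then addition–elimination of bromide at C4 of the pyranone) runs under amine buffering, so the dioxolane and the polyene should survive and the aromatic 4-bromopyranone should be the favoured isomer.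

Step 8
Reactants: 14 4-bromo-6-methyl-3-(2-{2-[(4E,8E)-5,9,13-trimethyltetradeca-1,4,8,12-tetraen-2-yl]-1,3-dioxolan-2-yl}propanoyl)-2H-pyran-2-one
Product: 15 (5S)-6,6-(ethylenedioxy)-3,5,7-trimethyl-5-[(2E,6E)-3,7,11-trimethyldodeca-2,6,10-trien-1-yl]-6,7-dihydro-1H-isochromene-1,8(5H)-dione (C7 epimers)
Conditions: Pd(OAc)2 (10 mol %), (R)-BINAP (20 mol %), HCO2Na (2 equiv), DMF, 80 °C, degassed
Reagents that add atoms: none
Why: Pd(OAc)2 and (R)-2,2'-bis(diphenylphosphino)-1,1'-binaphthyl give zerovalent palladium, which inserts into the electron-poor C4a–Br bond; syn carbopalladation of the C5 methylene then joins C4a to C5 and leaves a CH2–Pd group with no β-hydrogen, so bromide is exchanged for formate, CO2 is lost and reductive elimination from the alkyl hydride on divalent palladium forms the C5 methyl. The closest known reaction type is the enantioselective intramolecular reductive Heck reaction of aryl and alkenyl halides with 1,1-disubstituted alkenes and HCO2Na, which delivers methyl-bearing quaternary carbons. Ring A (C4a, C5, C6, C7, C8, C8a) closes in the 6-exo-trig mode, since the 7-endo mode would place palladium on the fully substituted C5 and strain the four-atom tether. The only new stereocentre, C5, is set by the chiral bisphosphine, which has to choose between the two enantiotopic faces of an alkene whose substituents (a CH2 terminus against the C6 ketal carbon and the farnesyl CH2) differ strongly, so the methyl/farnesyl pair never has to be told apart; the (5S) face is required. The step needs face selectivity, exo selectivity and an insertion that outruns formate reduction of the C4a–palladium bond and formate attack at C4a: the short tether holds the alkene next to palladium, the neopentyl intermediate cannot undergo β-hydride elimination, and the dioxolane keeps the C6 oxygen from displacing bromide. Both C7 epimers of 14 are expected to cyclise under ligand control to C7 epimers of 15 that converge in the last step.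

Step 9
Reactants: 15 (5S)-6,6-(ethylenedioxy)-3,5,7-trimethyl-5-[(2E,6E)-3,7,11-trimethyldodeca-2,6,10-trien-1-yl]-6,7-dihydro-1H-isochromene-1,8(5H)-dione
Product: 16 (5S)-8-hydroxy-3,5,7-trimethyl-5-[(2E,6E)-3,7,11-trimethyldodeca-2,6,10-trien-1-yl]-1H-isochromene-1,6(5H)-dione (5-farnesyl-isochromene)
Conditions: 1 M HCl/THF (1:4), rt → 40 °C
Reagents that add atoms: water, O
Why: Acid-catalysed ketal hydrolysis, assisted by enolisation of the C8 ketone, frees the C6 carbonyl, and the C6/C8 diketone should settle as the C7=C8 enol hydrogen-bonded to the lactone carbonyl, which erases C7, while the quaternary C5 cannot epimerise and dilute acid should leave the trisubstituted alkenes untouched.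

**Compound list**
1 | methyl 2-methyl-3-oxobutanoate | COC(=O)C(C)C(C)=O | starting material
2 | (2E,6E)-farnesyl bromide | CC(C)=CCC/C(C)=C/CC/C(C)=C/CBr | starting material
3 | sodium lithium dianion (1,3-bis-enolate) of 1 | [Na+].[Li+].C=C([O-])C(C)=C([O-])OC | intermediate
4 | methyl (6E,10E)-2,7,11,15-tetramethyl-3-oxohexadeca-6,10,14-trienoate | CC(C)=CCC/C(C)=C/CC/C(C)=C/CCC(=O)C(C)C(=O)OC | intermediate
5 | dilithium dianion (1,3-bis-enolate) of 4 | [Li+].[Li+].CC(C)=CCC/C(C)=C/CC/C(C)=C/CC=C([O-])C(C)=C([O-])OC | intermediate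
6 | methyl (6E,10E)-2,7,11,15-tetramethyl-3-oxo-4-[(phenylsulfanyl)methyl]hexadeca-6,10,14-trienoate | CC(C)=CCC/C(C)=C/CC/C(C)=C/CC(CSc1ccccc1)C(=O)C(C)C(=O)OC | intermediate
7 | methyl 2-{2-[(4E,8E)-5,9,13-trimethyl-1-(phenylsulfanyl)tetradeca-4,8,12-trien-2-yl]-1,3-dioxolan-2-yl}propanoate | CC(C)=CCC/C(C)=C/CC/C(C)=C/CC(CSc1ccccc1)C1(OCCO1)C(C)C(=O)OC | intermediate
8 | methyl 2-{2-[(4E,8E)-5,9,13-trimethyl-1-(phenylsulfinyl)tetradeca-4,8,12-trien-2-yl]-1,3-dioxolan-2-yl}propanoate | CC(C)=CCC/C(C)=C/CC/C(C)=C/CC(CS(=O)c1ccccc1)C1(OCCO1)C(C)C(=O)OC | intermediate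
9 | methyl 2-{2-[(4E,8E)-5,9,13-trimethyltetradeca-1,4,8,12-tetraen-2-yl]-1,3-dioxolan-2-yl}propanoate | CC(C)=CCC/C(C)=C/CC/C(C)=C/CC(=C)C1(OCCO1)C(C)C(=O)OC | intermediate
10 | 2-{2-[(4E,8E)-5,9,13-trimethyltetradeca-1,4,8,12-tetraen-2-yl]-1,3-dioxolan-2-yl}propanoic acid | CC(C)=CCC/C(C)=C/CC/C(C)=C/CC(=C)C1(OCCO1)C(C)C(=O)O | intermediate
11 | 4-hydroxy-6-methylpyran-2-one | Cc1cc(O)cc(=O)o1 | starting material
12 | 6-methyl-2-oxo-2H-pyran-4-yl 2-{2-[(4E,8E)-5,9,13-trimethyltetradeca-1,4,8,12-tetraen-2-yl]-1,3-dioxolan-2-yl}propanoate | CC(C)=CCC/C(C)=C/CC/C(C)=C/CC(=C)C1(OCCO1)C(C)C(=O)Oc1cc(C)oc(=O)c1 | intermediate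
13 | 4-hydroxy-6-methyl-3-(2-{2-[(4E,8E)-5,9,13-trimethyltetradeca-1,4,8,12-tetraen-2-yl]-1,3-dioxolan-2-yl}propanoyl)-2H-pyran-2-one | CC(C)=CCC/C(C)=C/CC/C(C)=C/CC(=C)C1(OCCO1)C(C)C(=O)c1c(O)cc(C)oc1=O | intermediate
14 | 4-bromo-6-methyl-3-(2-{2-[(4E,8E)-5,9,13-trimethyltetradeca-1,4,8,12-tetraen-2-yl]-1,3-dioxolan-2-yl}propanoyl)-2H-pyran-2-one | CC(C)=CCC/C(C)=C/CC/C(C)=C/CC(=C)C1(OCCO1)C(C)C(=O)c1c(Br)cc(C)oc1=O | intermediate
15 | (5S)-6,6-(ethylenedioxy)-3,5,7-trimethyl-5-[(2E,6E)-3,7,11-trimethyldodeca-2,6,10-trien-1-yl]-6,7-dihydro-1H-isochromene-1,8(5H)-dione (C7 epimers) | CC(C)=CCC/C(C)=C/CC/C(C)=C/C[C@]1(C)C2(OCCO2)C(C)C(=O)c2c1cc(C)oc2=O | intermediate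
16 | (5S)-8-hydroxy-3,5,7-trimethyl-5-[(2E,6E)-3,7,11-trimethyldodeca-2,6,10-trien-1-yl]-1H-isochromene-1,6(5H)-dione (5-farnesyl-isochromene) | CC(C)=CCC/C(C)=C/CC/C(C)=C/C[C@]1(C)C(=O)C(C)=C(O)c2c1cc(C)oc2=O | target

**Step count**
Total: 9 steps. Longest linear sequence: 9 steps (1 to 16); 11 enters at step 6.

**Steps most likely to fail**

1. Step 8. The two faces of the C5 alkene may be poorly discriminated while bromide stays on palladium and one phosphorus arm can dissociate. The fallback moves the source of enantiopurity from catalysis to resolution. It sets out from 14: cyclisation with an achiral catalyst (Pd(OAc)2, 1,1'-bis(diphenylphosphino)ferrocene, HCO2Na, DMF, 80 °C) should give the racemic spiro-dioxolane F1. Hydrolysis of F1 with 1 M HCl/THF should give racemic 5-farnesyl-isochromene F2. Preparative HPLC of F2 on an amylose tris(3,5-dimethylphenylcarbamate) phase then returns to the route at 16.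

2. Step 3. Ketal formation may stall at a ketone that sits between two branched carbons, and forcing it may cause loss of thiophenol by β-elimination or silyl enol ether formation. The fallback reverses the order of ketalisation and alkene formation. It sets out from 6: NaIO4 in MeOH/THF/H2O should give the β-keto sulfoxide F3, which is expected to lose benzenesulfenic acid on gentle warming (CH2Cl2, NaHCO3, 40 °C) because its β-hydrogen is α to the ketone, giving the α-methylene keto ester F4. F4 has a planar C5 and is less crowded; ketalised under the same aprotic conditions ((Me3SiOCH2)2, Me3SiOTf cat., CH2Cl2, −78 → −20 °C, no free diol and hence no oxa-Michael addition), it comes back to the route at 9.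

3. Step 7. The phosphonium reagent may activate the acyl oxygen in place of O4 or open the dioxolane, and the vinylogous acyl bromide may hydrolyse on isolation. The fallback replaces the halide by a sulfonate that is cyclised directly. It sets out from 13: PhNTf2, Et3N, CH2Cl2, 0 °C should give the pyranyl triflate F5. F5 is submitted to the reductive Heck conditions of step 8 (Pd(OAc)2, (R)-BINAP, HCO2Na, DMF, 60–80 °C), where oxidative addition gives a cationic palladium centre with both phosphorus atoms bound, and the sequence comes back to the route at 15.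

**Further compounds**
F1 | step 8 | racemic 6,6-(ethylenedioxy)-3,5,7-trimethyl-5-[(2E,6E)-3,7,11-trimethyldodeca-2,6,10-trien-1-yl]-6,7-dihydro-1H-isochromene-1,8(5H)-dione | CC(C)=CCC/C(C)=C/CC/C(C)=C/CC1(C)C2(OCCO2)C(C)C(=O)c2c1cc(C)oc2=O
F2 | step 8 | racemic 8-hydroxy-3,5,7-trimethyl-5-[(2E,6E)-3,7,11-trimethyldodeca-2,6,10-trien-1-yl]-1H-isochromene-1,6(5H)-dione | CC(C)=CCC/C(C)=C/CC/C(C)=C/CC1(C)C(=O)C(C)=C(O)c2c1cc(C)oc2=O
F3 | step 3 | methyl (6E,10E)-2,7,11,15-tetramethyl-3-oxo-4-[(phenylsulfinyl)methyl]hexadeca-6,10,14-trienoate | CC(C)=CCC/C(C)=C/CC/C(C)=C/CC(CS(=O)c1ccccc1)C(=O)C(C)C(=O)OC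
F4 | step 3 | methyl (6E,10E)-2,7,11,15-tetramethyl-4-methylidene-3-oxohexadeca-6,10,14-trienoate | CC(C)=CCC/C(C)=C/CC/C(C)=C/CC(=C)C(=O)C(C)C(=O)OC
F5 | step 7 | 6-methyl-2-oxo-3-(2-{2-[(4E,8E)-5,9,13-trimethyltetradeca-1,4,8,12-tetraen-2-yl]-1,3-dioxolan-2-yl}propanoyl)-2H-pyran-4-yl trifluoromethanesulfonate | CC(C)=CCC/C(C)=C/CC/C(C)=C/CC(=C)C1(OCCO1)C(C)C(=O)c1c(OS(=O)(=O)C(F)(F)F)cc(C)oc1=O
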